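**Strategy.** The benzene ring is disconnected into a four-carbon and a two-carbon piece. Ring atoms C3–C4–C5–C6 (Br, O, O, Br) form a mirror-symmetric diene unit, supplied by 2,5-dibromo-3,4-dimethoxythiophene 1,1-dioxide. C1–C2 (the carbonyl-bearing carbon and its brominated neighbour) come from methyl 3-bromopropiolate. A single Diels–Alder/SO2-extrusion operation forges C6–C1 and C2–C3, closes the carbocycle and delivers the hexasubstituted arene at the correct oxidation level, so all three C–Br bonds arrive pre-installed and no regiochemical question arises. The precursor is a non-aromatic cyclic sulfone diene with bromine on both termini and methoxy groups on the inner carbons. Ester-to-aldehyde adjustment and ether cleavage finish the synthesis.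

Key step: step 4

Remark: dimethyldioxirane is taken as a freshly prepared, titrated acetone solution whose preparation is not counted as a step. Bicyclic intermediate 9 is racemic (one enantiomer drawn) and its stereocentres vanish within the same step.

**Step 1**
Reactants: 1 3,4-dimethoxythiophene; 2 N-bromosuccinimide
Product: 4 2,5-dibromo-3,4-dimethoxythiophene, via 2-bromo-3,4-dimethoxythiophene 3 (not isolated)
Conditions: NBS (2.1 equiv), DMF, 0 °C → rt, dark; product used without storage
Reagents that add atoms: N-bromosuccinimide (compound 2), O=C1CCC(=O)N1Br
Why: Electrophilic aromatic bromination; the two α-positions are the only ring C–H sites and each is activated by sulfur and an adjacent methoxy group, so twofold substitution through monobromide 3 should be fast and clean.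

**Step 2**
Reactants: 4 2,5-dibromo-3,4-dimethoxythiophene
Product: 6 2,5-dibromo-3,4-dimethoxythiophene 1,1-dioxide, via thiophene 1-oxide 5 (not isolated)
Conditions: dimethyldioxirane (3 equiv, in acetone), CH2Cl2, −20 °C → rt
Reagents that add atoms: dimethyldioxirane, CC1(C)OO1
Why: Sulfide-to-sulfone oxidation by electrophilic oxygen transfer from a neutral dioxirane; the first transfer cancels the ring aromaticity, S-oxide 5 is shielded from Diels–Alder self-dimerisation by its α-bromines and should be oxidised further faster than it forms, and the acid-free medium spares the enol-ether units.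

**Step 3**
Reactants: 7 methyl propiolate; 2 N-bromosuccinimide
Product: 8 methyl 3-bromopropiolate
Conditions: NBS (1.1 equiv), AgNO3 (10 mol %), acetone, rt, dark; distillation under reduced pressure (lachrymator)
Reagents that add atoms: N-bromosuccinimide (compound 2), O=C1CCC(=O)N1Br
Why: Silver-catalysed electrophilic bromination of a terminal alkyne; AgNO3 forms the silver acetylide reversibly and NBS brominates it at carbon without touching the ester.

**Step 4**
Reactants: 6 2,5-dibromo-3,4-dimethoxythiophene 1,1-dioxide; 8 methyl 3-bromopropiolate
Product: 10 methyl 2,3,6-tribromo-4,5-dimethoxybenzoate, via 7-thianorbornadiene dioxide adduct 9 (not isolated)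
Conditions: 8 (3 equiv), PhMe, 110 °C, sealed tube, dark
Reagents that add atoms: none
Why: Sulfone 6 is a non-aromatic diene held s-cis whose termini are the β-carbons of two methoxy enol ethers, so its raised HOMO should engage the LUMO of electron-poor alkyne 8 in a concerted, suprafacial, thermally allowed (4+2) cycloaddition that forms C6–C1 and C2–C3 (target numbering) together. The six-membered carbocycle is closed by this intermolecular cycloaddition, both ring bonds being made in one event, and 7-thianorbornadiene dioxide 9 then expels SO2 in a cheletropic extrusion driven by aromatisation and loss of a gas. The closest known reaction type is the Diels–Alder/SO2-extrusion cascade of halogenated thiophene 1,1-dioxides with alkynes, which gives polyhalobenzenes. The two bridgehead stereocentres of 9 are fixed relative to each other by the bicycle itself (only the cis-bridged racemate is geometrically possible) and disappear on SO2 loss, so 10 has none. Because the diene has a mirror plane through sulfur, both orientations of the alkyne give the same arene; the selectivity required is cross-addition over self-dimerisation or decomposition of 6, which the α-bromines (hindering dimerisation) and the threefold excess of 8 should secure. The adduct aromatises without oxidant, base or elimination, so all three C–Br bonds should survive.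

**Step 5**
Reactants: 10 methyl 2,3,6-tribromo-4,5-dimethoxybenzoate
Product: 12 (2,3,6-tribromo-4,5-dimethoxyphenyl)methanol, via 2,3,6-tribromo-4,5-dimethoxybenzaldehyde 11 (not isolated)
Conditions: i-Bu2AlH (3 equiv), CH2Cl2, −78 → 0 °C; aq. potassium sodium tartrate
Reagents that add atoms: none
Why: Hydride reduction of an ester with a Lewis-acidic aluminium hydride; the aluminium hemiacetal collapses to aldehyde 11, which is reduced faster than the ester, and aryl bromides and aryl methyl ethers are inert at or below 0 °C.

**Step 6**
Reactants: 12 (2,3,6-tribromo-4,5-dimethoxyphenyl)methanol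
Product: 11 2,3,6-tribromo-4,5-dimethoxybenzaldehyde
Conditions: Dess–Martin periodinane (1.3 equiv), CH2Cl2, rt
Reagents that add atoms: none
Why: Dess–Martin oxidation of a primary benzylic alcohol; ligand exchange at iodine followed by α-hydrogen abstraction should stop at the aldehyde under anhydrous, nearly neutral conditions and tolerates the two flanking ortho bromines.

**Step 7**
Reactants: 11 2,3,6-tribromo-4,5-dimethoxybenzaldehyde
Product: 14 2,3,6-tribromo-4,5-dihydroxybenzaldehyde, via cyclic aryl bromoborate 13 (not isolated)
Conditions: BBr3 (4 equiv), CH2Cl2, −78 °C → rt; then H2O, 0 °C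
Reagents that add atoms: none
Why: Lewis-acid cleavage of aryl methyl ethers; boron coordinates each methoxy oxygen, bromide removes the methyl group by SN2 attack, the neighbouring oxygens collect in bromoborate 13 and water releases the catechol, while the aldehyde is only complexed reversibly and the aryl bromides are untouched.

**Compound list**
1 | 3,4-dimethoxythiophene | COc1cscc1OC | starting material
2 | N-bromosuccinimide | O=C1CCC(=O)N1Br | starting material
3 | 2-bromo-3,4-dimethoxythiophene (formed in the flask, not isolated) | COc1csc(Br)c1OC | intermediate
4 | 2,5-dibromo-3,4-dimethoxythiophene | COc1c(Br)sc(Br)c1OC | intermediate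
5 | 2,5-dibromo-3,4-dimethoxythiophene 1-oxide (formed in the flask, not isolated) | COC1=C(Br)S(=O)C(Br)=C1OC | intermediate
6 | 2,5-dibromo-3,4-dimethoxythiophene 1,1-dioxide | COC1=C(Br)S(=O)(=O)C(Br)=C1OC | intermediate
7 | methyl propiolate | C#CC(=O)OC | starting material
8 | methyl 3-bromopropiolate | COC(=O)C#CBr | intermediate
9 | methyl 1,3,4-tribromo-5,6-dimethoxy-7-thiabicyclo[2.2.1]hepta-2,5-diene-2-carboxylate 7,7-dioxide (racemic, one enantiomer drawn; formed in the flask, not isolated) | COC(=O)C1=C(Br)[C@]2(Br)C(OC)=C(OC)[C@@]1(Br)S2(=O)=O | intermediate
10 | methyl 2,3,6-tribromo-4,5-dimethoxybenzoate | COC(=O)c1c(Br)c(OC)c(OC)c(Br)c1Br | intermediate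
11 | 2,3,6-tribromo-4,5-dimethoxybenzaldehyde | O=Cc1c(Br)c(OC)c(OC)c(Br)c1Br | intermediate
12 | (2,3,6-tribromo-4,5-dimethoxyphenyl)methanol | OCc1c(Br)c(OC)c(OC)c(Br)c1Br | intermediate
13 | 2,4,6,7-tetrabromo-1,3,2-benzodioxaborole-5-carbaldehyde (formed in the flask, not isolated) | O=Cc1c(Br)c2OB(Br)Oc2c(Br)c1Br | intermediate
14 | 2,3,6-tribromo-4,5-dihydroxybenzaldehyde | O=Cc1c(Br)c(O)c(O)c(Br)c1Br | target

**Step count**
Total: 7 steps. Longest linear sequence: 6 steps (steps 1, 2, 4, 5, 6, 7 from compound 1); step 3 is a one-step branch.

**Steps most likely to fail**

1. Step 4. The cross-cycloaddition may be outrun by thermal decomposition or self-dimerisation of the sulfone, or the crowded transition state that creates two fully substituted bridgeheads may not be reached before the bromoalkyne degrades. The fallback builds the same ring from a diene that needs no SO2 loss and sets out from compound 8. A normal-demand Diels–Alder reaction of 8 with commercial 2,3-dimethoxybuta-1,3-diene (C=C(OC)C(=C)OC) in PhMe at 80 °C should give methyl 2-bromo-4,5-dimethoxycyclohexa-1,4-diene-1-carboxylate F1. Dehydrogenation with DDQ at rt should give methyl 2-bromo-4,5-dimethoxybenzoate F2. Exhaustive electrophilic bromination (excess Br2, catalytic Fe powder, CHCl3, reflux) at the two remaining ring positions, each ortho to a methoxy group, returns to the route at compound 10.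

2. Step 2. Oxygen transfer may stall at the S-oxide stage, which then dimerises, or the electron-rich ring may be attacked at carbon, leading to ring opening or oxidative polymerisation of the dibromide. The fallback inverts the order of halogenation and oxidation and sets out from compound 1. Lithiation and silylation at both α-positions (n-BuLi then Me3SiCl, carried out twice, THF, −78 °C) should give 3,4-dimethoxy-2,5-bis(trimethylsilyl)thiophene F3. This electron-rich, α-blocked thiophene should be oxidised by mCPBA in CH2Cl2 to 3,4-dimethoxy-2,5-bis(trimethylsilyl)thiophene 1,1-dioxide F4. Ipso-bromodesilylation with Br2 and AgBF4 (CH2Cl2, 0 °C) returns to the route at compound 6.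

3. Step 5. Hydride delivery to a carbonyl shielded by two ortho bromines may be slow, and forcing it may start reductive loss of aryl bromine. The fallback leaves the carbonyl untouched in its first operation and sets out from compound 10. LiI in ethyl acetate at reflux should cleave the methyl ester by SN2 attack of iodide on the O-methyl carbon, giving after acidification 2,3,6-tribromo-4,5-dimethoxybenzoic acid F5. BH3·SMe2 in THF should reduce the acid through its acyloxyborane, leaving aryl bromides and methyl ethers alone, and returns to the route at compound 12.

**Further compounds**
F1 | step 4 | methyl 2-bromo-4,5-dimethoxycyclohexa-1,4-diene-1-carboxylate | COC(=O)C1=C(Br)CC(OC)=C(OC)C1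
F2 | step 4 | methyl 2-bromo-4,5-dimethoxybenzoate | COC(=O)c1cc(OC)c(OC)cc1Br
F3 | step 2 | 3,4-dimethoxy-2,5-bis(trimethylsilyl)thiophene | COc1c([Si](C)(C)C)sc([Si](C)(C)C)c1OC
F4 | step 2 | 3,4-dimethoxy-2,5-bis(trimethylsilyl)thiophene 1,1-dioxide | COC1=C([Si](C)(C)C)S(=O)(=O)C([Si](C)(C)C)=C1OC
F5 | step 5 | 2,3,6-tribromo-4,5-dimethoxybenzoic acid | O=C(O)c1c(Br)c(OC)c(OC)c(Br)c1Br
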